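**Plan**
Retrosynthesis: the two benzyl ethers are put back and the C3 aldehyde and the chain-end CH2OH are both taken back to ethyl esters; the benzofuran is then cut at C3–C3a and O1–C7a.
Enabling feature (ring A = benzo ring, ring C = 2-aryl group): O1–C2=C3 is the enol O–C=C of a ring C aroylacetate, and C3a and C7a are neighbouring ring A carbons that can carry iodine and bromine.
Forward: the ring A bromo-iodoarene (four steps from 4-bromo-2-methoxyaniline) and the ring C keto ester (two steps from methyl 3-O-methylgallate) are joined in step 7, which closes the furan, the only ring made in the route.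
Afterwards both esters are reduced, only the benzofuranyl carbinol is oxidised to the aldehyde, and the benzyl ethers are cleaved.
Stereochemistry: the target has no stereocentre and no configured double bond, so nothing has to be controlled.

Key step: step 7

Remark on the chemistry: the chain terminus is carried through the coupling as an ethyl ester, so that a single hydride reduction later sets both CH2OH groups; 4-bromo-2-methoxyaniline, ethyl acrylate, methyl 3-O-methylgallate and ethyl acetate are taken as commercial.

**Route**

Step 1
Reactants: 1 4-bromo-2-methoxyaniline; 2 ethyl acrylate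
Product: 3 ethyl (E)-3-(4-amino-3-methoxyphenyl)prop-2-enoate
Conditions: Pd(OAc)2 (2 mol%), P(o-tol)3 (8 mol%), Et3N, DMF, 100 °C
Reagents that add atoms: none
Why: Mizoroki–Heck coupling of an aryl bromide with an acrylate tolerates a free aniline and should give the E-cinnamate by syn insertion and syn β-hydride elimination, the alkene geometry being of no consequence because it is hydrogenated next.

Step 2
Reactants: 3 ethyl (E)-3-(4-amino-3-methoxyphenyl)prop-2-enoate
Product: 4 ethyl 3-(4-amino-3-methoxyphenyl)propanoate
Conditions: H2 (1 atm), 10% Pd/C, EtOH, rt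
Reagents that add atoms: none
Why: catalytic hydrogenation of a conjugated alkene is placed before any halogen or benzyl ether is present, so nothing else in the molecule can be reduced.

Step 3
Reactants: 4 ethyl 3-(4-amino-3-methoxyphenyl)propanoate
Product: 5 ethyl 3-(4-amino-3-iodo-5-methoxyphenyl)propanoate
Conditions: NIS (1.05 equiv), MeCN, 0 °C → rt, dark
Reagents that add atoms: N-iodosuccinimide, O=C1CCC(=O)N1I
Why: electrophilic aromatic iodination is directed by the free amino group, the strongest donor, whose para position holds the side chain and whose other ortho position holds the methoxy group, so only the remaining ortho carbon should be attacked.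

Step 4
Reactants: 5 ethyl 3-(4-amino-3-iodo-5-methoxyphenyl)propanoate
Product: 7 ethyl 3-(4-bromo-3-iodo-5-methoxyphenyl)propanoate, via arenediazonium bromide 6 (not isolated)
Conditions: t-BuONO, CuBr2, MeCN, 0 → 60 °C
Reagents that add atoms: copper dibromide, [Cu+2].[Br-].[Br-]
Why: aprotic Sandmeyer bromination, in which the alkyl nitrite diazotises the aniline and CuBr2 transfers bromine to the aryl radical, avoids aqueous acid and should leave the ethyl ester and the C–I bond intact.

Step 5
Reactants: 8 methyl 3-O-methylgallate (methyl 3,4-dihydroxy-5-methoxybenzoate)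
Product: 9 methyl 3,4-bis(benzyloxy)-5-methoxybenzoate
Conditions: BnBr (2.4 equiv), K2CO3, DMF, 60 °C
Reagents that add atoms: benzyl bromide, BrCc1ccccc1
Why: Williamson ether synthesis on the two phenols proceeds with carbonate in dry DMF, a base too weak to touch the methyl ester.

Step 6
Reactants: 9 methyl 3,4-bis(benzyloxy)-5-methoxybenzoate; 10 ethyl acetate
Product: 12 ethyl 3-[3,4-bis(benzyloxy)-5-methoxyphenyl]-3-oxopropanoate, via lithium enolate of ethyl acetate 11 (not isolated)
Conditions: LiN(SiMe3)2 (3 equiv), 10 (3 equiv), THF, −78 °C; then 9, −78 → 0 °C; aq NH4Cl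
Reagents that add atoms: none
Why: crossed Claisen condensation of the preformed ester enolate with the non-enolisable aryl ester is driven to completion by deprotonation of the β-keto ester product by the excess base.

Step 7
Reactants: 7 ethyl 3-(4-bromo-3-iodo-5-methoxyphenyl)propanoate; 12 ethyl 3-[3,4-bis(benzyloxy)-5-methoxyphenyl]-3-oxopropanoate
Product: 14 ethyl 2-[3,4-bis(benzyloxy)-5-methoxyphenyl]-5-(3-ethoxy-3-oxopropyl)-7-methoxy-1-benzofuran-3-carboxylate, via α-aryl β-keto ester 13 (not isolated)
Conditions: CuI (10 mol%), K2CO3 (3 equiv, dry), THF, 100 °C, sealed tube, Ar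
Reagents that add atoms: none
Why: K2CO3 deprotonates 12 and CuI gives a chelated enolate of monovalent copper, which should undergo oxidative addition at the weaker C–I bond of 7 and C–C reductive elimination (Hurtley/Ullmann-type α-arylation of a 1,3-dicarbonyl compound), forming C3–C3a and giving 13. The doubly activated C–H of 13 is deprotonated at once, and in the resulting enolate the ketone oxygen lies beside the ortho C–Br bond, so a second, now intramolecular, Ullmann-type O-arylation forms O1–C7a. The closest known reaction is the CuI-catalysed domino coupling of 1-bromo-2-iodobenzenes with β-keto esters to 2,3-disubstituted benzofurans. The furan is the only ring closed, in a 5-exo sense, by attack of the enolate oxygen on the brominated ring A carbon through a copper-bridged six-membered metallacycle of trivalent copper that reductively eliminates C–O. No stereocentre is formed, since the α-carbon of 13 becomes the sp2 carbon C3. The step needs carbon to go to C3a and oxygen to C7a, which is secured by the faster reaction of C–I than C–Br with the soft copper enolate (the hindered C–Br bond reacting only once the oxygen is held next to it), and it needs closure through the ketone oxygen, which carries more of the enolate charge than the ester oxygen and leads to the aromatic furan.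

Step 8
Reactants: 14 ethyl 2-[3,4-bis(benzyloxy)-5-methoxyphenyl]-5-(3-ethoxy-3-oxopropyl)-7-methoxy-1-benzofuran-3-carboxylate
Product: 15 3-{2-[3,4-bis(benzyloxy)-5-methoxyphenyl]-3-(hydroxymethyl)-7-methoxy-1-benzofuran-5-yl}propan-1-ol
Conditions: i-Bu2AlH (6 equiv), CH2Cl2, −78 → 0 °C; aq potassium sodium tartrate
Reagents that add atoms: none
Why: hydride reduction of esters with i-Bu2AlH should take both ethyl esters to primary alcohols while benzyl ethers, methyl ethers and the benzofuran are inert.

Step 9
Reactants: 15 3-{2-[3,4-bis(benzyloxy)-5-methoxyphenyl]-3-(hydroxymethyl)-7-methoxy-1-benzofuran-5-yl}propan-1-ol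
Product: 16 2-[3,4-bis(benzyloxy)-5-methoxyphenyl]-5-(3-hydroxypropyl)-7-methoxy-1-benzofuran-3-carbaldehyde
Conditions: MnO2 (activated, excess), CH2Cl2, rt
Reagents that add atoms: none
Why: chemoselective MnO2 oxidation acts only on activated (benzylic or allylic type) alcohols, so the hydroxymethyl group on C3 of the benzofuran should give the aldehyde while the saturated primary alcohol of the chain stays untouched.

Step 10
Reactants: 16 2-[3,4-bis(benzyloxy)-5-methoxyphenyl]-5-(3-hydroxypropyl)-7-methoxy-1-benzofuran-3-carbaldehyde
Product: 17 Mururin C, 2-(3,4-dihydroxy-5-methoxyphenyl)-5-(3-hydroxypropyl)-7-methoxy-1-benzofuran-3-carbaldehyde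
Conditions: BCl3 (1 M in CH2Cl2), C6HMe5, CH2Cl2, −78 °C; then MeOH
Reagents that add atoms: none
Why: Lewis acid cleavage of aryl benzyl ethers by BCl3 at −78 °C, with pentamethylbenzene as a non-basic trap for the benzyl cation, should free the catechol without touching the aryl methyl ethers, the aldehyde or the primary alcohol, whose borate is solvolysed on quench.

**Compound list**
1 | 4-bromo-2-methoxyaniline | COc1cc(Br)ccc1N | starting material
2 | ethyl acrylate | C=CC(=O)OCC | starting material
3 | ethyl (E)-3-(4-amino-3-methoxyphenyl)prop-2-enoate | CCOC(=O)/C=C/c1ccc(N)c(OC)c1 | intermediate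
4 | ethyl 3-(4-amino-3-methoxyphenyl)propanoate | CCOC(=O)CCc1ccc(N)c(OC)c1 | intermediate
5 | ethyl 3-(4-amino-3-iodo-5-methoxyphenyl)propanoate | CCOC(=O)CCc1cc(I)c(N)c(OC)c1 | intermediate
6 | 4-(3-ethoxy-3-oxopropyl)-2-iodo-6-methoxybenzenediazonium bromide (not isolated) | CCOC(=O)CCc1cc(I)c([N+]#N)c(OC)c1.[Br-] | intermediate
7 | ethyl 3-(4-bromo-3-iodo-5-methoxyphenyl)propanoate | CCOC(=O)CCc1cc(I)c(Br)c(OC)c1 | intermediate
8 | methyl 3-O-methylgallate (methyl 3,4-dihydroxy-5-methoxybenzoate) | COC(=O)c1cc(O)c(O)c(OC)c1 | starting material
9 | methyl 3,4-bis(benzyloxy)-5-methoxybenzoate | COC(=O)c1cc(OC)c(OCc2ccccc2)c(OCc2ccccc2)c1 | intermediate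
10 | ethyl acetate | CCOC(C)=O | starting material
11 | lithium enolate of ethyl acetate (not isolated) | [Li+].[O-]C(=C)OCC | intermediate
12 | ethyl 3-[3,4-bis(benzyloxy)-5-methoxyphenyl]-3-oxopropanoate | CCOC(=O)CC(=O)c1cc(OC)c(OCc2ccccc2)c(OCc2ccccc2)c1 | intermediate
13 | ethyl 2-[2-bromo-5-(3-ethoxy-3-oxopropyl)-3-methoxyphenyl]-3-[3,4-bis(benzyloxy)-5-methoxyphenyl]-3-oxopropanoate (not isolated; racemic at the α-carbon, which becomes sp2) | CCOC(=O)CCc1cc(OC)c(Br)c(c1)C(C(=O)OCC)C(=O)c1cc(OC)c(OCc2ccccc2)c(OCc2ccccc2)c1 | intermediate
14 | ethyl 2-[3,4-bis(benzyloxy)-5-methoxyphenyl]-5-(3-ethoxy-3-oxopropyl)-7-methoxy-1-benzofuran-3-carboxylate | CCOC(=O)CCc1cc(OC)c2oc(-c3cc(OC)c(OCc4ccccc4)c(OCc4ccccc4)c3)c(C(=O)OCC)c2c1 | intermediate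
15 | 3-{2-[3,4-bis(benzyloxy)-5-methoxyphenyl]-3-(hydroxymethyl)-7-methoxy-1-benzofuran-5-yl}propan-1-ol | OCCCc1cc(OC)c2oc(-c3cc(OC)c(OCc4ccccc4)c(OCc4ccccc4)c3)c(CO)c2c1 | intermediate
16 | 2-[3,4-bis(benzyloxy)-5-methoxyphenyl]-5-(3-hydroxypropyl)-7-methoxy-1-benzofuran-3-carbaldehyde | OCCCc1cc(OC)c2oc(-c3cc(OC)c(OCc4ccccc4)c(OCc4ccccc4)c3)c(C=O)c2c1 | intermediate
17 | Mururin C | COc1cc(-c2oc3c(OC)cc(CCCO)cc3c2C=O)cc(O)c1O | target

**Count**
Total steps: 10. Longest linear sequence: 8 steps (steps 1–4, then 7–10, from 4-bromo-2-methoxyaniline); the ring C branch (steps 5 and 6) joins at step 7.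

**Steps most likely to fail**

Step 7. Carbonate at 100 °C may cleave the aroyl group from 12 or 13 by retro-Claisen attack. The sequence may also stall after the C–C coupling, because the C–Br bond, flanked by the methoxy group and the new substituent, enters the C–O coupling slowly. The fallback sets out from 7 and 12 and runs the two bond formations as separate operations. CuI with L-proline and Cs2CO3 in DMSO at 40 °C should arylate the keto ester at the C–I bond only, so that ethyl 2-[2-bromo-5-(3-ethoxy-3-oxopropyl)-3-methoxyphenyl]-3-[3,4-bis(benzyloxy)-5-methoxyphenyl]-3-oxopropanoate 13 can be isolated. The furan would then be closed by a palladium-catalysed intramolecular C–O coupling of its enolate (Pd2(dba)3, DPEphos, Cs2CO3, toluene, 100 °C), in which zerovalent palladium inserts into the hindered C–Br bond more readily than copper. This comes back to the route at 14 and needs no compound outside the list (F0).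

Step 3. With the saturated chain in place the ring is very electron-rich, so iodination may lose positional control (attack para to the methoxy group), run on to a di-iodide or oxidise the aniline. The fallback sets out from 3, where the conjugated acrylate deactivates the two ring positions next to it. NIS in MeCN should then iodinate only ortho to nitrogen and give ethyl (E)-3-(4-amino-3-iodo-5-methoxyphenyl)prop-2-enoate F1. Aprotic Sandmeyer bromination (t-BuONO, CuBr2, MeCN) through 4-[(E)-3-ethoxy-3-oxoprop-1-en-1-yl]-2-iodo-6-methoxybenzenediazonium bromide F2 would give ethyl (E)-3-(4-bromo-3-iodo-5-methoxyphenyl)prop-2-enoate F3. Diimide (TsNHNH2, NaOAc, THF/H2O, reflux) would then reduce the alkene without touching C–I or C–Br and come back to the route at 7.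

Step 9. The oxidation may lose chemoselectivity (the saturated alcohol reacting as well) or stop short on MnO2 of low activity. The fallback sets out from 15 and oxidises both alcohols on purpose (Dess–Martin periodinane, NaHCO3, CH2Cl2) to 2-[3,4-bis(benzyloxy)-5-methoxyphenyl]-7-methoxy-5-(3-oxopropyl)-1-benzofuran-3-carbaldehyde F4. Only the saturated aldehyde would then be reduced, with NaBH4 in EtOH/CH2Cl2 at −78 °C; the benzofuran-3-carbaldehyde is a vinylogous formate deactivated by O1 and should survive. This comes back to the route at 16.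

**Further compounds**
F0 | step 7 | none | none
F1 | step 3 | ethyl (E)-3-(4-amino-3-iodo-5-methoxyphenyl)prop-2-enoate | CCOC(=O)/C=C/c1cc(I)c(N)c(OC)c1
F2 | step 3 | 4-[(E)-3-ethoxy-3-oxoprop-1-en-1-yl]-2-iodo-6-methoxybenzenediazonium bromide | CCOC(=O)/C=C/c1cc(I)c([N+]#N)c(OC)c1.[Br-]
F3 | step 3 | ethyl (E)-3-(4-bromo-3-iodo-5-methoxyphenyl)prop-2-enoate | CCOC(=O)/C=C/c1cc(I)c(Br)c(OC)c1
F4 | step 9 | 2-[3,4-bis(benzyloxy)-5-methoxyphenyl]-7-methoxy-5-(3-oxopropyl)-1-benzofuran-3-carbaldehyde | O=CCCc1cc(OC)c2oc(-c3cc(OC)c(OCc4ccccc4)c(OCc4ccccc4)c3)c(C=O)c2c1
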